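**Retrosynthetic overview**

1. Ring A is the 2,3-diarylbenzofuran, ring B the 2,3-dihydrobenzofuran that carries the styryl link at C5, and ring C the 2,3-dihydrobenzofuran bound through its C4 to C3 of ring B. The nine O–Me bonds are cleaved last, and the E-alkene between C4 of ring A and C5 of ring B comes from Horner–Wadsworth–Emmons olefination of aldehyde 28 with phosphonate 37.
2. The furan part of ring C (O1–C2 and C2–C3) comes from a [4+1] annulation of an ortho-quinone methide with a chiral 4-methoxybenzyl sulfonium ylide. The quinone methide goes back through benzhydrol 20 and benzophenone 19 to benzodioxinone 16, whose carbonyl carbon is C3 of ring C.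
3. The strategy rests on the benzo ring of ring C (C3a, C4, C5, C6, C7, C7a): a resorcinol with oxygen on C6 and C7a, the C3 carbon on C3a and C3 of ring B on C4, which is the pattern of a 6-substituted 2,4-dihydroxybenzoate. It is built by aldol cycloaromatisation of diketo-dioxinone 14 (bond C3a–C4), so the crowded ring B–ring C bond is the acyl bond of acid 8 and is never made by coupling.
4. Ring B comes from Rh-carbene C–H insertion of aryldiazoacetate 5 and base epimerisation to trans acid 8; ring A from cyclodehydration of aryloxy ketone 31 and C2 arylation.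
5. Order of ring formation: furan ring of ring B (step 4), benzo ring of ring C (step 8), furan ring of ring C (step 14); furan ring of ring A (step 17) in a separate branch; the halves are joined in step 22.

Key step: step 8

Assumption: Rh2(S-PTTL)4 is taken to give the 2R cis ester 6, and the ylide from (1R,4R,5R)-isothiocineole to give C2 of ring C as S; if either sense proved opposite, the mirror-image catalyst or sulfide would be used with no other change.

**Route**

Step 1
Reactants: 1 5-bromo-2-hydroxyphenylacetic acid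
Product: 2 methyl 2-(5-bromo-2-hydroxyphenyl)acetate
Conditions: MeOH, H2SO4 (cat.), reflux
Reagents that add atoms: methanol, CO
Why: Fischer esterification in excess methanol, which also reopens any benzofuran-2(3H)-one formed by lactonisation.

Step 2
Reactants: 2 methyl 2-(5-bromo-2-hydroxyphenyl)acetate; 3 4-methoxybenzyl chloride
Product: 4 methyl 2-{5-bromo-2-[(4-methoxybenzyl)oxy]phenyl}acetate
Conditions: K2CO3, n-Bu4NI (cat.), DMF, rt
Reagents that add atoms: none
Why: Williamson ether synthesis on the phenoxide; K2CO3 is too weak to alkylate the ester α-carbon.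

Step 3
Reactants: 4 methyl 2-{5-bromo-2-[(4-methoxybenzyl)oxy]phenyl}acetate
Product: 5 methyl 2-{5-bromo-2-[(4-methoxybenzyl)oxy]phenyl}-2-diazoacetate
Conditions: 4-acetamidobenzenesulfonyl azide, DBU, MeCN, 0 °C → rt
Reagents that add atoms: 4-acetamidobenzenesulfonyl azide, CC(=O)Nc1ccc(cc1)S(=O)(=O)N=[N+]=[N-]
Why: Regitz diazo transfer: DBU forms the arylacetate enolate, which takes the terminal N2 unit of the sulfonyl azide and releases the sulfonamide.

Step 4
Reactants: 5 methyl 2-{5-bromo-2-[(4-methoxybenzyl)oxy]phenyl}-2-diazoacetate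
Product: 6 methyl (2R,3S)-5-bromo-2-(4-methoxyphenyl)-2,3-dihydro-1-benzofuran-3-carboxylate (cis)
Conditions: Rh2(S-PTTL)4 (dirhodium tetrakis[N-phthaloyl-(S)-tert-leucinate], 1 mol %), toluene, −60 °C
Reagents that add atoms: none
Why: Intramolecular C–H insertion of the donor/acceptor Rh-carbene into the ether-activated 4-methoxybenzylic C–H closes the five-membered ring; the compact transition state gives the cis ester, and the chiral carboxylate ligands select one of the two enantiotopic benzylic hydrogens, which sets C2 as R (and C3 as S).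

Step 5
Reactants: 6 methyl (2R,3S)-5-bromo-2-(4-methoxyphenyl)-2,3-dihydro-1-benzofuran-3-carboxylate
Product: 8 (2R,3R)-5-bromo-2-(4-methoxyphenyl)-2,3-dihydro-1-benzofuran-3-carboxylic acid, via trans methyl ester 7 (not isolated)
Conditions: NaOMe (cat.), MeOH, rt; then aq. NaOH, rt; HCl work-up
Reagents that add atoms: sodium hydroxide, [Na+].[OH-]
Why: Base epimerisation then saponification: methoxide enolises the ester and C3 settles in the more stable trans arrangement while the non-acidic C2 keeps the configuration from step 4; the acid can be recrystallised to raise its enantiomeric purity.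

Step 6
Reactants: 9 2,2,6-trimethyl-4H-1,3-dioxin-4-one
Product: 11 2,2-dimethyl-6-(2-oxopropyl)-4H-1,3-dioxin-4-one, via lithium dienolate 10 (not isolated)
Conditions: LiN(SiMe3)2, THF, −78 °C; then AcCl, −78 °C; aq. NH4Cl
Reagents that add atoms: acetyl chloride, CC(Cl)=O
Why: Vinylogous Claisen acylation: kinetic deprotonation of the 6-methyl group gives the lithium dienolate, which is C-acylated at its γ-carbon; 9 is used in excess because 11 is the stronger acid.

Step 7
Reactants: 8 (2R,3R)-5-bromo-2-(4-methoxyphenyl)-2,3-dihydro-1-benzofuran-3-carboxylic acid; 11 2,2-dimethyl-6-(2-oxopropyl)-4H-1,3-dioxin-4-one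
Product: 14 6-{4-[(2R,3R)-5-bromo-2-(4-methoxyphenyl)-2,3-dihydro-1-benzofuran-3-yl]-2,4-dioxobutyl}-2,2-dimethyl-4H-1,3-dioxin-4-one, via acyl imidazole 12 (not isolated), via dilithium dianion 13 (not isolated)
Conditions: 8, 1,1'-carbonyldiimidazole, THF, rt; separately 11 (excess), LiN(iPr)2, THF, −78 °C, then ZnEt2; add 12, −78 → −20 °C; aq. NH4Cl
Reagents that add atoms: none
Why: Claisen-type C-acylation: the dianion of 11 reacts at its terminal, last-formed carbanion centre with the acyl imidazole; transmetalation to zinc lowers the basicity so that acyl transfer outruns deprotonation at C3 of ring B, any epimerisation there returns to trans, and the excess dianion absorbs the imidazole N–H set free in the activation.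

Step 8
Reactants: 14 6-{4-[(2R,3R)-5-bromo-2-(4-methoxyphenyl)-2,3-dihydro-1-benzofuran-3-yl]-2,4-dioxobutyl}-2,2-dimethyl-4H-1,3-dioxin-4-one
Product: 15 5-[(2R,3R)-5-bromo-2-(4-methoxyphenyl)-2,3-dihydro-1-benzofuran-3-yl]-7-hydroxy-2,2-dimethyl-4H-1,3-benzodioxin-4-one
Conditions: Et3N, CH2Cl2, rt
Reagents that add atoms: none
Why: Et3N deprotonates 14 to the extended dienolate of the dioxinone, whose α-carbon (C5 of the dioxinone) attacks the terminal ketone bonded to C3 of ring B; E1cB loss of water and enolisation of the remaining ring ketone then give the arene, with the new bond between the later C3a and C4 of ring C. The closest known reaction type is the amine- or carbonate-mediated cycloaromatisation of diketo-dioxinones (masked 3,5,7-triketo esters) to isopropylidene-protected β-resorcylates, the laboratory counterpart of the polyketide aldol folding that leads to orsellinic acid. The one ring that closes is the six-membered carbocycle, formed by 6-exo-trig attack of the enolate carbon on the ketone (the carbonyl oxygen stays outside the ring). No stereocentre is created; C3 of ring B is α to the reacting ketone and may enolise, but trans is the more stable arrangement, C2 is not acidic, and β-elimination of the aryloxide is held back because the C2–O bond lies near the plane of the enolate. The step needs C-aldol closure onto the terminal ketone in preference to O-cyclisation to a pyranone or Claisen attack on the carboxyl carbon: the dioxinone ties that carbon up as a vinylogous acetal ester and makes its α-carbon the nucleophile, the central carbonyl is held as the enolate, and only the terminal ketone can be reached through a six-membered transition state that ends in an arene. The acetonide that remains tells the two phenol oxygens apart (C7a–O masked, C6–OH free) and keeps the carboxyl carbon as the future C3 of ring C.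

Step 9
Reactants: 15 5-[(2R,3R)-5-bromo-2-(4-methoxyphenyl)-2,3-dihydro-1-benzofuran-3-yl]-7-hydroxy-2,2-dimethyl-4H-1,3-benzodioxin-4-one
Product: 16 5-[(2R,3R)-5-bromo-2-(4-methoxyphenyl)-2,3-dihydro-1-benzofuran-3-yl]-7-methoxy-2,2-dimethyl-4H-1,3-benzodioxin-4-one
Conditions: MeI, K2CO3, acetone, reflux
Reagents that add atoms: iodomethane, CI
Why: Williamson methylation of the free phenol; the acetonide-masked phenol and the lactone-type carbonyl are inert to K2CO3 in an aprotic solvent.

Step 10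
Reactants: 16 5-[(2R,3R)-5-bromo-2-(4-methoxyphenyl)-2,3-dihydro-1-benzofuran-3-yl]-7-methoxy-2,2-dimethyl-4H-1,3-benzodioxin-4-one; 17 1-bromo-3,5-dimethoxybenzene
Product: 19 {2-[(2R,3R)-5-bromo-2-(4-methoxyphenyl)-2,3-dihydro-1-benzofuran-3-yl]-6-hydroxy-4-methoxyphenyl}(3,5-dimethoxyphenyl)methanone, via 3,5-dimethoxyphenylmagnesium bromide 18 (not isolated)
Conditions: 17, Mg, THF, reflux; then 16, THF, 0 °C → rt; aq. NH4Cl
Reagents that add atoms: none
Why: Grignard addition–elimination at the benzodioxinone carbonyl: the tetrahedral adduct collapses with loss of acetone to a magnesium ortho-phenoxide ketone, whose chelated, electron-rich carbonyl resists a second addition; the aryl bromide of ring B does not exchange with an aryl Grignard reagent.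

Step 11
Reactants: 19 {2-[(2R,3R)-5-bromo-2-(4-methoxyphenyl)-2,3-dihydro-1-benzofuran-3-yl]-6-hydroxy-4-methoxyphenyl}(3,5-dimethoxyphenyl)methanone
Product: 20 3-[(2R,3R)-5-bromo-2-(4-methoxyphenyl)-2,3-dihydro-1-benzofuran-3-yl]-2-[(3,5-dimethoxyphenyl)(hydroxy)methyl]-5-methoxyphenol (both carbinol epimers)
Conditions: NaBH4, THF/MeOH, 0 °C → rt; aq. NH4Cl
Reagents that add atoms: none
Why: Hydride reduction of the diaryl ketone; the configuration of the carbinol carbon does not matter because this carbon becomes trigonal again in step 14.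

Step 12
Reactants: 20 3-[(2R,3R)-5-bromo-2-(4-methoxyphenyl)-2,3-dihydro-1-benzofuran-3-yl]-2-[(3,5-dimethoxyphenyl)(hydroxy)methyl]-5-methoxyphenol
Product: 21 3-[(2R,3R)-5-bromo-2-(4-methoxyphenyl)-2,3-dihydro-1-benzofuran-3-yl]-2-[(3,5-dimethoxyphenyl)(4-methylbenzenesulfonyl)methyl]-5-methoxyphenol
Conditions: 4-methylbenzenesulfinic acid, CH2Cl2, rt
Reagents that add atoms: 4-methylbenzenesulfinic acid, Cc1ccc(cc1)S(O)=O
Why: Acid-assisted SN1 substitution: the sulfinic acid ionises the electron-rich benzhydrol (cation stabilised by the ortho-hydroxy and para-methoxy groups) and the sulfinate captures it through sulfur, giving a base-labile precursor of the ortho-quinone methide.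

Step 13
Reactants: 22 (1R,4R,5R)-4,7,7-trimethyl-6-thiabicyclo[3.2.1]octane (isothiocineole); 3 4-methoxybenzyl chloride
Product: 23 (1R,4R,5R,6R)-6-(4-methoxybenzyl)-4,7,7-trimethyl-6-thioniabicyclo[3.2.1]octane tetrafluoroborate
Conditions: NaBF4, CH2Cl2/H2O, rt
Reagents that add atoms: sodium tetrafluoroborate, [Na+].F[B-](F)(F)F
Why: S-alkylation of the sulfide by the reactive benzylic chloride with exchange of chloride for tetrafluoroborate in the two-phase system; the bicyclic framework exposes one lone pair of sulfur, so a single sulfonium diastereomer should form.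

Step 14
Reactants: 21 3-[(2R,3R)-5-bromo-2-(4-methoxyphenyl)-2,3-dihydro-1-benzofuran-3-yl]-2-[(3,5-dimethoxyphenyl)(4-methylbenzenesulfonyl)methyl]-5-methoxyphenol; 23 (1R,4R,5R,6R)-6-(4-methoxybenzyl)-4,7,7-trimethyl-6-thioniabicyclo[3.2.1]octane tetrafluoroborate
Product: 26 (2R,3R)-5-bromo-3-[(2S,3S)-3-(3,5-dimethoxyphenyl)-6-methoxy-2-(4-methoxyphenyl)-2,3-dihydro-1-benzofuran-4-yl]-2-(4-methoxyphenyl)-2,3-dihydro-1-benzofuran, via ortho-quinone methide 24 (not isolated), via sulfonium ylide 25 (not isolated)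
Conditions: Cs2CO3, MeCN/CH2Cl2, −20 °C → rt
Reagents that add atoms: none
Why: Proposed new method: Cs2CO3 converts 21 into ortho-quinone methide 24 by 1,4-elimination of sulfinate and 23 into ylide 25; the ylide carbon adds to the exocyclic carbon of 24 (conjugate addition driven by rearomatisation), and the phenoxide of the betaine displaces the sulfide at the benzylic carbon with inversion (5-exo-tet), closing the O1–C2 bond of ring C. The closest known reactions are the [4+1] annulation of ortho-quinone methides with sulfur ylides to trans-2,3-dihydrobenzofurans, shown mainly with achiral or carbonyl-stabilised ylides, and the asymmetric epoxidation of aldehydes with benzyl ylides of isothiocineole; a chiral benzylic sulfonium ylide on a quinone methide that already carries stereocentres is not documented. The chiral sulfide should fix the reacting face of the ylide and so C2 (S), and the faster closure of the betaine that places the two aryl groups trans should set C3 (S); reagent control is needed because the stereocentres of ring B are too remote from C2 to be relied on.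

Step 15
Reactants: 26 (2R,3R)-5-bromo-3-[(2S,3S)-3-(3,5-dimethoxyphenyl)-6-methoxy-2-(4-methoxyphenyl)-2,3-dihydro-1-benzofuran-4-yl]-2-(4-methoxyphenyl)-2,3-dihydro-1-benzofuran
Product: 28 (2R,3R)-3-[(2S,3S)-3-(3,5-dimethoxyphenyl)-6-methoxy-2-(4-methoxyphenyl)-2,3-dihydro-1-benzofuran-4-yl]-2-(4-methoxyphenyl)-2,3-dihydro-1-benzofuran-5-carbaldehyde, via aryllithium 27 (not isolated)
Conditions: n-BuLi, THF, −78 °C; then DMF, −78 °C → rt; aq. NH4Cl
Reagents that add atoms: N,N-dimethylformamide, CN(C)C=O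
Why: Bromine–lithium exchange is faster at −78 °C than any deprotonation, and formylation of the aryllithium with DMF (Bouveault reaction) gives the aldehyde on work-up.

Step 16
Reactants: 29 methyl 3-hydroxy-5-methoxybenzoate; 30 2-bromo-1-(3,5-dimethoxyphenyl)ethan-1-one
Product: 31 methyl 3-[2-(3,5-dimethoxyphenyl)-2-oxoethoxy]-5-methoxybenzoate
Conditions: K2CO3, acetone, reflux
Reagents that add atoms: none
Why: Williamson ether synthesis with an α-bromo ketone (fast SN2 at the carbonyl-activated carbon).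

Step 17
Reactants: 31 methyl 3-[2-(3,5-dimethoxyphenyl)-2-oxoethoxy]-5-methoxybenzoate
Product: 32 methyl 3-(3,5-dimethoxyphenyl)-6-methoxy-1-benzofuran-4-carboxylate
Conditions: Bi(OTf)3 (10 mol %), CH2Cl2, reflux
Reagents that add atoms: none
Why: Lewis-acid-catalysed cyclodehydration (intramolecular Friedel–Crafts hydroxyalkylation, then loss of water): closure should take place at the arene carbon between the ether oxygen and the ester, which is para to the methoxy group, as in electrophilic substitution of 3,5-dialkoxybenzoates; a regioisomer from closure between the two oxygens would be removed by chromatography.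

Step 18
Reactants: 32 methyl 3-(3,5-dimethoxyphenyl)-6-methoxy-1-benzofuran-4-carboxylate; 33 4-bromoanisole
Product: 34 methyl 3-(3,5-dimethoxyphenyl)-6-methoxy-2-(4-methoxyphenyl)-1-benzofuran-4-carboxylate
Conditions: Pd(OAc)2 (5 mol %), PCy3·HBF4, PivOH, K2CO3, DMA, 110 °C
Reagents that add atoms: none
Why: Pd-catalysed direct C–H arylation of the benzofuran C2–H (concerted metalation–deprotonation assisted by pivalate), the only heteroaryl C–H in 32.

Step 19
Reactants: 34 methyl 3-(3,5-dimethoxyphenyl)-6-methoxy-2-(4-methoxyphenyl)-1-benzofuran-4-carboxylate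
Product: 35 [3-(3,5-dimethoxyphenyl)-6-methoxy-2-(4-methoxyphenyl)-1-benzofuran-4-yl]methanol
Conditions: LiAlH4, THF, 0 °C; aqueous work-up
Reagents that add atoms: none
Why: LiAlH4 reduction of the ester to the benzylic alcohol.

Step 20
Reactants: 35 [3-(3,5-dimethoxyphenyl)-6-methoxy-2-(4-methoxyphenyl)-1-benzofuran-4-yl]methanol
Product: 36 4-(bromomethyl)-3-(3,5-dimethoxyphenyl)-6-methoxy-2-(4-methoxyphenyl)-1-benzofuran
Conditions: PBr3, CH2Cl2, 0 °C
Reagents that add atoms: phosphorus tribromide, BrP(Br)Br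
Why: Conversion of the benzylic alcohol into the bromide (bromide displaces the phosphite ester by SN2).

Step 21
Reactants: 36 4-(bromomethyl)-3-(3,5-dimethoxyphenyl)-6-methoxy-2-(4-methoxyphenyl)-1-benzofuran
Product: 37 diethyl {[3-(3,5-dimethoxyphenyl)-6-methoxy-2-(4-methoxyphenyl)-1-benzofuran-4-yl]methyl}phosphonate
Conditions: P(OEt)3, neat, 130 °C
Reagents that add atoms: triethyl phosphite, CCOP(OCC)OCC
Why: Michaelis–Arbuzov reaction of the benzylic bromide.

Step 22
Reactants: 28 (2R,3R)-3-[(2S,3S)-3-(3,5-dimethoxyphenyl)-6-methoxy-2-(4-methoxyphenyl)-2,3-dihydro-1-benzofuran-4-yl]-2-(4-methoxyphenyl)-2,3-dihydro-1-benzofuran-5-carbaldehyde; 37 diethyl {[3-(3,5-dimethoxyphenyl)-6-methoxy-2-(4-methoxyphenyl)-1-benzofuran-4-yl]methyl}phosphonate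
Product: 38 3-(3,5-dimethoxyphenyl)-6-methoxy-2-(4-methoxyphenyl)-4-[(E)-2-{(2R,3R)-3-[(2S,3S)-3-(3,5-dimethoxyphenyl)-6-methoxy-2-(4-methoxyphenyl)-2,3-dihydro-1-benzofuran-4-yl]-2-(4-methoxyphenyl)-2,3-dihydro-1-benzofuran-5-yl}ethenyl]-1-benzofuran (nonamethyl ether of the target)
Conditions: KOtBu added to 28 and 37 in THF, 0 °C → rt
Reagents that add atoms: none
Why: Horner–Wadsworth–Emmons olefination; a benzylic phosphonate carbanion and an aryl aldehyde give the E-stilbene, and tert-butoxide can reach no epimerisable centre in either partner.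

Step 23
Reactants: 38 nonamethyl ether of the target
Product: 39 CNP0135983.1, 3-(3,5-dihydroxyphenyl)-2-(4-hydroxyphenyl)-4-[(E)-2-{(2R,3R)-3-[(2S,3S)-3-(3,5-dihydroxyphenyl)-6-hydroxy-2-(4-hydroxyphenyl)-2,3-dihydro-1-benzofuran-4-yl]-2-(4-hydroxyphenyl)-2,3-dihydro-1-benzofuran-5-yl}ethenyl]-1-benzofuran-6-ol
Conditions: BCl3, n-Bu4NI, CH2Cl2, −78 → 0 °C; then H2O
Reagents that add atoms: none
Why: Lewis-acid demethylation of aryl methyl ethers: BCl3 activates each ether oxygen and iodide removes the methyl group by SN2, a combination milder than BBr3 and run cold to limit ionisation of the benzylic C2–O bonds and protonation of the stilbene; aqueous work-up hydrolyses the aryl borates.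

**Compound list**

1 | 5-bromo-2-hydroxyphenylacetic acid | OC(=O)Cc1cc(Br)ccc1O | starting material
2 | methyl 2-(5-bromo-2-hydroxyphenyl)acetate | COC(=O)Cc1cc(Br)ccc1O | intermediate
3 | 4-methoxybenzyl chloride | COc1ccc(CCl)cc1 | starting material
4 | methyl 2-{5-bromo-2-[(4-methoxybenzyl)oxy]phenyl}acetate | COC(=O)Cc1cc(Br)ccc1OCc1ccc(OC)cc1 | intermediate
5 | methyl 2-{5-bromo-2-[(4-methoxybenzyl)oxy]phenyl}-2-diazoacetate | COC(=O)C(=[N+]=[N-])c1cc(Br)ccc1OCc1ccc(OC)cc1 | intermediate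
6 | methyl (2R,3S)-5-bromo-2-(4-methoxyphenyl)-2,3-dihydro-1-benzofuran-3-carboxylate (cis) | Brc1ccc2c(c1)[C@H](C(=O)OC)[C@H](c1ccc(OC)cc1)O2 | intermediate
7 | methyl (2R,3R)-5-bromo-2-(4-methoxyphenyl)-2,3-dihydro-1-benzofuran-3-carboxylate (trans) | Brc1ccc2c(c1)[C@@H](C(=O)OC)[C@H](c1ccc(OC)cc1)O2 | intermediate (not isolated)
8 | (2R,3R)-5-bromo-2-(4-methoxyphenyl)-2,3-dihydro-1-benzofuran-3-carboxylic acid | Brc1ccc2c(c1)[C@@H](C(O)=O)[C@H](c1ccc(OC)cc1)O2 | intermediate
9 | 2,2,6-trimethyl-4H-1,3-dioxin-4-one | CC1=CC(=O)OC(C)(C)O1 | starting material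
10 | lithium dienolate of 9 (lithium 2,2-dimethyl-6-methylidene-6H-1,3-dioxin-4-olate) | [Li+].C=C1C=C([O-])OC(C)(C)O1 | intermediate (not isolated)
11 | 2,2-dimethyl-6-(2-oxopropyl)-4H-1,3-dioxin-4-one | CC(=O)CC1=CC(=O)OC(C)(C)O1 | intermediate
12 | 1-{[(2R,3R)-5-bromo-2-(4-methoxyphenyl)-2,3-dihydro-1-benzofuran-3-yl]carbonyl}-1H-imidazole | Brc1ccc2c(c1)[C@@H](C(=O)n1ccnc1)[C@H](c1ccc(OC)cc1)O2 | intermediate (not isolated)
13 | dilithium dianion of 11 | [Li+].[Li+].C=C([O-])C=C1C=C([O-])OC(C)(C)O1 | intermediate (not isolated)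
14 | 6-{4-[(2R,3R)-5-bromo-2-(4-methoxyphenyl)-2,3-dihydro-1-benzofuran-3-yl]-2,4-dioxobutyl}-2,2-dimethyl-4H-1,3-dioxin-4-one | Brc1ccc2c(c1)[C@@H](C(=O)CC(=O)CC1=CC(=O)OC(C)(C)O1)[C@H](c1ccc(OC)cc1)O2 | intermediate
15 | 5-[(2R,3R)-5-bromo-2-(4-methoxyphenyl)-2,3-dihydro-1-benzofuran-3-yl]-7-hydroxy-2,2-dimethyl-4H-1,3-benzodioxin-4-one | Brc1ccc2c(c1)[C@@H](c1cc(O)cc3OC(C)(C)OC(=O)c13)[C@H](c1ccc(OC)cc1)O2 | intermediate
16 | 5-[(2R,3R)-5-bromo-2-(4-methoxyphenyl)-2,3-dihydro-1-benzofuran-3-yl]-7-methoxy-2,2-dimethyl-4H-1,3-benzodioxin-4-one | Brc1ccc2c(c1)[C@@H](c1cc(OC)cc3OC(C)(C)OC(=O)c13)[C@H](c1ccc(OC)cc1)O2 | intermediate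
17 | 1-bromo-3,5-dimethoxybenzene | COc1cc(Br)cc(OC)c1 | starting material
18 | 3,5-dimethoxyphenylmagnesium bromide | COc1cc(cc(OC)c1)[Mg]Br | intermediate (not isolated)
19 | {2-[(2R,3R)-5-bromo-2-(4-methoxyphenyl)-2,3-dihydro-1-benzofuran-3-yl]-6-hydroxy-4-methoxyphenyl}(3,5-dimethoxyphenyl)methanone | Brc1ccc2c(c1)[C@@H](c1cc(OC)cc(O)c1C(=O)c1cc(OC)cc(OC)c1)[C@H](c1ccc(OC)cc1)O2 | intermediate
20 | 3-[(2R,3R)-5-bromo-2-(4-methoxyphenyl)-2,3-dihydro-1-benzofuran-3-yl]-2-[(3,5-dimethoxyphenyl)(hydroxy)methyl]-5-methoxyphenol (carbinol epimers) | Brc1ccc2c(c1)[C@@H](c1cc(OC)cc(O)c1C(O)c1cc(OC)cc(OC)c1)[C@H](c1ccc(OC)cc1)O2 | intermediate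
21 | 3-[(2R,3R)-5-bromo-2-(4-methoxyphenyl)-2,3-dihydro-1-benzofuran-3-yl]-2-[(3,5-dimethoxyphenyl)(4-methylbenzenesulfonyl)methyl]-5-methoxyphenol | Brc1ccc2c(c1)[C@@H](c1cc(OC)cc(O)c1C(c1cc(OC)cc(OC)c1)S(=O)(=O)c1ccc(C)cc1)[C@H](c1ccc(OC)cc1)O2 | intermediate
22 | (1R,4R,5R)-4,7,7-trimethyl-6-thiabicyclo[3.2.1]octane (isothiocineole) | C[C@@H]1CC[C@@H]2C[C@H]1SC2(C)C | starting material
23 | (1R,4R,5R,6R)-6-(4-methoxybenzyl)-4,7,7-trimethyl-6-thioniabicyclo[3.2.1]octane tetrafluoroborate | C[C@@H]1CC[C@@H]2C[C@H]1[S@@+](Cc1ccc(OC)cc1)C2(C)C.F[B-](F)(F)F | intermediate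
24 | 5-[(2R,3R)-5-bromo-2-(4-methoxyphenyl)-2,3-dihydro-1-benzofuran-3-yl]-6-[(3,5-dimethoxyphenyl)methylidene]-3-methoxycyclohexa-2,4-dien-1-one (ortho-quinone methide) | Brc1ccc2c(c1)[C@@H](C1=CC(OC)=CC(=O)C1=Cc1cc(OC)cc(OC)c1)[C@H](c1ccc(OC)cc1)O2 | intermediate (not isolated)
25 | (4-methoxyphenyl)[(1R,4R,5R,6R)-4,7,7-trimethyl-6-thioniabicyclo[3.2.1]octan-6-yl]methanide (sulfonium ylide) | C[C@@H]1CC[C@@H]2C[C@H]1[S@@+]([CH-]c1ccc(OC)cc1)C2(C)C | intermediate (not isolated)
26 | (2R,3R)-5-bromo-3-[(2S,3S)-3-(3,5-dimethoxyphenyl)-6-methoxy-2-(4-methoxyphenyl)-2,3-dihydro-1-benzofuran-4-yl]-2-(4-methoxyphenyl)-2,3-dihydro-1-benzofuran | Brc1ccc2c(c1)[C@@H](c1cc(OC)cc3c1[C@H](c1cc(OC)cc(OC)c1)[C@@H](c1ccc(OC)cc1)O3)[C@H](c1ccc(OC)cc1)O2 | intermediate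
27 | aryllithium from 26 (lithium in place of bromine at C5 of ring B) | [Li]c1ccc2c(c1)[C@@H](c1cc(OC)cc3c1[C@H](c1cc(OC)cc(OC)c1)[C@@H](c1ccc(OC)cc1)O3)[C@H](c1ccc(OC)cc1)O2 | intermediate (not isolated)
28 | (2R,3R)-3-[(2S,3S)-3-(3,5-dimethoxyphenyl)-6-methoxy-2-(4-methoxyphenyl)-2,3-dihydro-1-benzofuran-4-yl]-2-(4-methoxyphenyl)-2,3-dihydro-1-benzofuran-5-carbaldehyde | O=Cc1ccc2c(c1)[C@@H](c1cc(OC)cc3c1[C@H](c1cc(OC)cc(OC)c1)[C@@H](c1ccc(OC)cc1)O3)[C@H](c1ccc(OC)cc1)O2 | intermediate
29 | methyl 3-hydroxy-5-methoxybenzoate | COC(=O)c1cc(O)cc(OC)c1 | starting material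
30 | 2-bromo-1-(3,5-dimethoxyphenyl)ethan-1-one | COc1cc(cc(OC)c1)C(=O)CBr | starting material
31 | methyl 3-[2-(3,5-dimethoxyphenyl)-2-oxoethoxy]-5-methoxybenzoate | COC(=O)c1cc(OCC(=O)c2cc(OC)cc(OC)c2)cc(OC)c1 | intermediate
32 | methyl 3-(3,5-dimethoxyphenyl)-6-methoxy-1-benzofuran-4-carboxylate | COC(=O)c1cc(OC)cc2occ(-c3cc(OC)cc(OC)c3)c12 | intermediate
33 | 4-bromoanisole | COc1ccc(Br)cc1 | starting material
34 | methyl 3-(3,5-dimethoxyphenyl)-6-methoxy-2-(4-methoxyphenyl)-1-benzofuran-4-carboxylate | COC(=O)c1cc(OC)cc2oc(-c3ccc(OC)cc3)c(-c3cc(OC)cc(OC)c3)c12 | intermediate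
35 | [3-(3,5-dimethoxyphenyl)-6-methoxy-2-(4-methoxyphenyl)-1-benzofuran-4-yl]methanol | OCc1cc(OC)cc2oc(-c3ccc(OC)cc3)c(-c3cc(OC)cc(OC)c3)c12 | intermediate
36 | 4-(bromomethyl)-3-(3,5-dimethoxyphenyl)-6-methoxy-2-(4-methoxyphenyl)-1-benzofuran | BrCc1cc(OC)cc2oc(-c3ccc(OC)cc3)c(-c3cc(OC)cc(OC)c3)c12 | intermediate
37 | diethyl {[3-(3,5-dimethoxyphenyl)-6-methoxy-2-(4-methoxyphenyl)-1-benzofuran-4-yl]methyl}phosphonate | CCOP(=O)(OCC)Cc1cc(OC)cc2oc(-c3ccc(OC)cc3)c(-c3cc(OC)cc(OC)c3)c12 | intermediate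
38 | nonamethyl ether of the target (full name in step 22) | COc1ccc(-c2oc3cc(OC)cc(/C=C/c4ccc5c(c4)[C@@H](c4cc(OC)cc6c4[C@H](c4cc(OC)cc(OC)c4)[C@@H](c4ccc(OC)cc4)O6)[C@H](c4ccc(OC)cc4)O5)c3c2-c2cc(OC)cc(OC)c2)cc1 | intermediate
39 | CNP0135983.1 (full name in step 23) | Oc1ccc(-c2oc3cc(O)cc(/C=C/c4ccc5c(c4)[C@@H](c4cc(O)cc6c4[C@H](c4cc(O)cc(O)c4)[C@@H](c4ccc(O)cc4)O6)[C@H](c4ccc(O)cc4)O5)c3c2-c2cc(O)cc(O)c2)cc1 | target

**Step count and risks**

Total step count: 23. Longest linear sequence: 15 steps (steps 1–5, 7–12, 14, 15, 22, 23).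

Steps most likely to fail:

1. Step 14 (proposed new method). The ylide may add to the quinone methide with poor facial selectivity if the chiral sulfide and the stereocentres of ring B are mismatched. Reversible betaine formation may erode reagent control, and addition to the crowded methide carbon may be slower than decomposition of the 4-methoxybenzyl ylide. The fallback uses known donor/donor carbene chemistry; it sets out from benzophenone 19 and comes back at 26. Benzophenone 19 is O-alkylated with 3 (K2CO3, DMF) to the 4-methoxybenzyl ether F1, which is condensed with hydrazine under forcing conditions to the hydrazone F2. Oxidation with MnO2 in CH2Cl2 gives the diaryldiazomethane F3. Rh2(S-PTAD)4 (dirhodium tetrakis[(S)-(1-adamantyl)(N-phthalimido)acetate], or its mirror image if the sense requires) then effects intramolecular C–H insertion into the benzylic ether C–H to the cis-2,3-diaryl-2,3-dihydrobenzofuran F4, with the catalyst setting C3 of ring C as S. Brief treatment with BF3·OEt2 in CH2Cl2 ionises the C2–O bond to the 4-methoxybenzylic cation and recloses it to the more stable trans isomer, which is 26.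

2. Step 8. Aldol closure at the ketone shielded by ring B may be slow, so that O-cyclisation to a pyranone, retro-Claisen cleavage of the 1,3-diketone, or β-elimination of the aryloxide from the enolate at C3 of ring B (which would erode C2) may compete. The fallback unmasks the carboxyl carbon before the ring is closed; it sets out from 14 and comes back at 15. Heating 14 in toluene at 110 °C with tert-butanol expels acetone and traps the acylketene as the tert-butyl triketo ester F5. Aldol aromatisation of this open-chain triketo ester with Cs2CO3 in methanol, then aqueous HCl, gives the tert-butyl resorcylate F6. CF3CO2H, (CF3CO)2O and acetone then cleave the tert-butyl ester and close the acetonide to 15.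

3. Step 23. Acid may ionise the benzylic C2–O bonds of rings B and C and protonate the electron-rich stilbene, leading to ring opening, cyclisation onto the neighbouring resorcinol rings, or oligomerisation before all nine methyl ethers are cleaved. The fallback removes the methyl groups before the stilbene exists; it sets out from bromide 26 and alcohol 35 and comes back at 39.
   - Rings B and C: 26 is demethylated with BBr3 in CH2Cl2 to the pentaphenol bromide F7 and acetylated (Ac2O, pyridine) to the pentaacetate F8.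
   - Ring A: 35 is oxidised with MnO2 to the aldehyde F9 and demethylated with BCl3/n-Bu4NI to the tetrahydroxy aldehyde F10. Excess Ph3P=CH2 (Wittig reaction) gives the tetrahydroxy styrene F11, which is acetylated to the tetraacetoxy styrene F12.
   - Joining: Heck coupling of F8 with F12 (Pd(OAc)2, P(o-tol)3, Et3N, DMF, 100 °C) gives the E-stilbene nonaacetate F13, and K2CO3 in methanol at 0 °C removes the acetates to give 39.

**Further compounds**

F1 | step 14 | {2-[(2R,3R)-5-bromo-2-(4-methoxyphenyl)-2,3-dihydro-1-benzofuran-3-yl]-4-methoxy-6-[(4-methoxybenzyl)oxy]phenyl}(3,5-dimethoxyphenyl)methanone | Brc1ccc2c(c1)[C@@H](c1cc(OC)cc(OCc3ccc(OC)cc3)c1C(=O)c1cc(OC)cc(OC)c1)[C@H](c1ccc(OC)cc1)O2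
F2 | step 14 | hydrazone of F1 | Brc1ccc2c(c1)[C@@H](c1cc(OC)cc(OCc3ccc(OC)cc3)c1C(=NN)c1cc(OC)cc(OC)c1)[C@H](c1ccc(OC)cc1)O2
F3 | step 14 | diaryldiazomethane from F2 | Brc1ccc2c(c1)[C@@H](c1cc(OC)cc(OCc3ccc(OC)cc3)c1C(=[N+]=[N-])c1cc(OC)cc(OC)c1)[C@H](c1ccc(OC)cc1)O2
F4 | step 14 | (2R,3R)-5-bromo-3-[(2R,3S)-3-(3,5-dimethoxyphenyl)-6-methoxy-2-(4-methoxyphenyl)-2,3-dihydro-1-benzofuran-4-yl]-2-(4-methoxyphenyl)-2,3-dihydro-1-benzofuran (ring C cis) | Brc1ccc2c(c1)[C@@H](c1cc(OC)cc3c1[C@H](c1cc(OC)cc(OC)c1)[C@H](c1ccc(OC)cc1)O3)[C@H](c1ccc(OC)cc1)O2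
F5 | step 8 | tert-butyl 7-[(2R,3R)-5-bromo-2-(4-methoxyphenyl)-2,3-dihydro-1-benzofuran-3-yl]-3,5,7-trioxoheptanoate | Brc1ccc2c(c1)[C@@H](C(=O)CC(=O)CC(=O)CC(=O)OC(C)(C)C)[C@H](c1ccc(OC)cc1)O2
F6 | step 8 | tert-butyl 2-[(2R,3R)-5-bromo-2-(4-methoxyphenyl)-2,3-dihydro-1-benzofuran-3-yl]-4,6-dihydroxybenzoate | Brc1ccc2c(c1)[C@@H](c1cc(O)cc(O)c1C(=O)OC(C)(C)C)[C@H](c1ccc(OC)cc1)O2
F7 | step 23 | (2R,3R)-5-bromo-3-[(2S,3S)-3-(3,5-dihydroxyphenyl)-6-hydroxy-2-(4-hydroxyphenyl)-2,3-dihydro-1-benzofuran-4-yl]-2-(4-hydroxyphenyl)-2,3-dihydro-1-benzofuran | Brc1ccc2c(c1)[C@@H](c1cc(O)cc3c1[C@H](c1cc(O)cc(O)c1)[C@@H](c1ccc(O)cc1)O3)[C@H](c1ccc(O)cc1)O2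
F8 | step 23 | pentaacetate of F7 | Brc1ccc2c(c1)[C@@H](c1cc(OC(C)=O)cc3c1[C@H](c1cc(OC(C)=O)cc(OC(C)=O)c1)[C@@H](c1ccc(OC(C)=O)cc1)O3)[C@H](c1ccc(OC(C)=O)cc1)O2
F9 | step 23 | 3-(3,5-dimethoxyphenyl)-6-methoxy-2-(4-methoxyphenyl)-1-benzofuran-4-carbaldehyde | O=Cc1cc(OC)cc2oc(-c3ccc(OC)cc3)c(-c3cc(OC)cc(OC)c3)c12
F10 | step 23 | 3-(3,5-dihydroxyphenyl)-6-hydroxy-2-(4-hydroxyphenyl)-1-benzofuran-4-carbaldehyde | O=Cc1cc(O)cc2oc(-c3ccc(O)cc3)c(-c3cc(O)cc(O)c3)c12
F11 | step 23 | 5-[4-ethenyl-6-hydroxy-2-(4-hydroxyphenyl)-1-benzofuran-3-yl]benzene-1,3-diol | C=Cc1cc(O)cc2oc(-c3ccc(O)cc3)c(-c3cc(O)cc(O)c3)c12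
F12 | step 23 | tetraacetate of F11 | C=Cc1cc(OC(C)=O)cc2oc(-c3ccc(OC(C)=O)cc3)c(-c3cc(OC(C)=O)cc(OC(C)=O)c3)c12
F13 | step 23 | nonaacetate of 39 | CC(=O)Oc1ccc(-c2oc3cc(OC(C)=O)cc(/C=C/c4ccc5c(c4)[C@@H](c4cc(OC(C)=O)cc6c4[C@H](c4cc(OC(C)=O)cc(OC(C)=O)c4)[C@@H](c4ccc(OC(C)=O)cc4)O6)[C@H](c4ccc(OC(C)=O)cc4)O5)c3c2-c2cc(OC(C)=O)cc(OC(C)=O)c2)cc1
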